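**Retrosynthetic overview**

- The target (7R,8R,8'R) has one ring to build: a 3,4-trans-disubstituted oxolane (O, C9, C8, C8', C9'). C8 carries the aryl B carbinol carbon C7 and C8' carries the aryl A benzylic carbon C7'.
- Feature used: each half of the ring is an O–CH2–CH unit with one exocyclic carbon. C9–C8–C7 (C7 at carbonyl level) is acrolein, and O–C9'–C8'=C7'(NO2)(aryl A) is a γ-hydroxy nitroalkene in which the nitro group is a removable activator at C7'.
- Disconnections, last first: the O-benzyl groups (hydrogenolysis); C7–aryl B (aryl Grignard plus aldehyde, 1,2-induction from C8); C7'–H (radical denitration); O–C9 and C8–C8' together (amine-catalysed oxa-Michael/Michael annulation, which closes the oxolane); C8'=C7' (Henry reaction and dehydration); C7'–aryl A (Pd-catalysed arylation of nitromethane).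
- One benzyl-protected aryl bromide supplies both aryl A and aryl B.

Key step: step 6

Remark: lignan locants are used. C7 is the carbinol carbon with aryl B, C8 and C9 are the ring CH and ring CH2 next to it; C7' is the benzylic CH2 with aryl A, C8' and C9' are the ring CH and ring CH2 on that side. Stereocentres that are destroyed later (both in 6, the nitro-bearing carbon in 13) are carried as mixtures. The catalyst of step 6 is (R)-α,α-diphenylprolinol trimethylsilyl ether, SMILES C1C[C@@H](NC1)C(c1ccccc1)(c1ccccc1)O[Si](C)(C)C.

**Route**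

Step 1
Reactants: 1 4-bromo-2-methoxyphenol
Product: 2 1-(benzyloxy)-4-bromo-2-methoxybenzene
Conditions: BnBr, K2CO3, DMF, rt
Reagents that add atoms: benzyl bromide, BrCc1ccccc1
Why: Williamson ether synthesis (phenoxide SN2 on benzyl bromide) gives a phenol protection that should survive the coupling, amine, radical and organomagnesium steps and leave by hydrogenolysis.

Step 2
Reactants: 2 1-(benzyloxy)-4-bromo-2-methoxybenzene; 3 nitromethane
Product: 4 1-(benzyloxy)-2-methoxy-4-(nitromethyl)benzene
Conditions: Pd2(dba)3 (2.5 mol%), XPhos (6 mol%), Cs2CO3, 4 Å MS, MeNO2 as solvent, 50 °C; aq. NH4Cl work-up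
Reagents that add atoms: none
Why: Palladium-catalysed cross-coupling of an aryl bromide with the nitronate of nitromethane (oxidative addition to zerovalent palladium, nitronate transfer, reductive elimination) should give the arylnitromethane in one step, avoiding the nitrite ester formation expected from nitrite displacement on an electron-rich benzylic halide, with excess nitromethane holding back diarylation.

Step 3
Reactants: 4 1-(benzyloxy)-2-methoxy-4-(nitromethyl)benzene; 5 (tert-butyldimethylsilyloxy)acetaldehyde
Product: 6 1-[4-(benzyloxy)-3-methoxyphenyl]-3-[(tert-butyldimethylsilyl)oxy]-1-nitropropan-2-ol (diastereomer mixture)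
Conditions: Et3N (0.3 equiv), THF, 0 °C to rt
Reagents that add atoms: none
Why: Henry (nitroaldol) reaction of the acidic benzylic nitronate with an unhindered α-silyloxy aldehyde forms the C7'–C8' bond; the two new stereocentres are not controlled because the next step removes them.

Step 4
Reactants: 6 1-[4-(benzyloxy)-3-methoxyphenyl]-3-[(tert-butyldimethylsilyl)oxy]-1-nitropropan-2-ol
Product: 8 tert-butyl{[(E)-3-(4-benzyloxy-3-methoxyphenyl)-3-nitroprop-2-en-1-yl]oxy}dimethylsilane, via secondary mesylate 7 (not isolated)
Conditions: MsCl, Et3N, CH2Cl2, −40 to 0 °C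
Reagents that add atoms: none
Why: O-mesylation followed by E1cB elimination across the acidic benzylic α-nitro C–H should give the conjugated nitroalkene as the favoured E isomer (CH2OSi trans to nitro, cis to the twisted aryl ring); the alkene geometry has no bearing on the later ring stereocentres.

Step 5
Reactants: 8 tert-butyl{[(E)-3-(4-benzyloxy-3-methoxyphenyl)-3-nitroprop-2-en-1-yl]oxy}dimethylsilane
Product: 9 (E)-3-[4-(benzyloxy)-3-methoxyphenyl]-3-nitroprop-2-en-1-ol
Conditions: HF (48% aq.), MeCN, 0 °C
Reagents that add atoms: none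
Why: Acidic fluoride desilylation of the primary silyl ether frees the hydroxyl without the basic conditions that would isomerise or oligomerise the nitroalkene; 9 is used without storage.

Step 6
Reactants: 9 (E)-3-[4-(benzyloxy)-3-methoxyphenyl]-3-nitroprop-2-en-1-ol; 10 acrolein
Product: 13 (3R,4S)-4-{[4-(benzyloxy)-3-methoxyphenyl](nitro)methyl}oxolane-3-carbaldehyde, via acrolein iminium benzoate 11 (not isolated), via oxa-Michael enamine 12 (not isolated)
Conditions: (R)-α,α-diphenylprolinol trimethylsilyl ether (20 mol%), PhCO2H (20 mol%), CHCl3, 0 °C to rt, acrolein (1.5 equiv) added slowly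
Reagents that add atoms: none
Why: The amine condenses with acrolein to iminium ion 11, the primary hydroxyl of 9 adds reversibly to its unsubstituted β-carbon (bond O–C9), and enamine 12 then attacks C8' of the tethered nitroalkene through its α-carbon C8 (bond C8–C8'), after which nitronate protonation and hydrolysis release 13 and the amine. The closest known reaction type is the diarylprolinol silyl ether catalysed oxa-Michael/Michael domino reaction of enals with γ-hydroxy enones and with 2-hydroxy-β-nitrostyrenes. The oxolane closes in the 5-exo-trig mode, the C8'=C7' bond staying outside the ring. C8 is set by the catalyst, whose C(Ph)2OSiMe3 group shields one face of the E-enamine so that C8' arrives on the open face (R at C8 with the R-configured amine, by the shielding model that accounts for aldehyde–nitroalkene Michael additions); C8' is set relative to C8 by an envelope transition state that keeps the enamine and the aryl(nitro)methylene unit on opposite sides (trans); C7' is left uncontrolled because it becomes CH2. The step needs O-alkylation before C-alkylation and ring closure in preference to acrolein oligomerisation or a second Michael addition of the product nitronate to acrolein; the irreversible C–C closure drains the oxa-Michael equilibrium, and the acid co-catalyst, low temperature and small excess of acrolein hold back the side reactions.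

Step 7
Reactants: 13 (3R,4S)-4-{[4-(benzyloxy)-3-methoxyphenyl](nitro)methyl}oxolane-3-carbaldehyde
Product: 14 (3R,4R)-4-[4-(benzyloxy)-3-methoxybenzyl]oxolane-3-carbaldehyde
Conditions: Bu3SnH, AIBN, toluene, 90 °C
Reagents that add atoms: none
Why: Radical denitration of a secondary benzylic nitro compound: Bu3Sn• adds to the nitro group, the adduct fragments to the stabilised C7' radical, and this takes hydrogen from Bu3SnH; the radical could reach the aldehyde only through a four-membered ring, and C8 and C8' are not touched.

Step 8
Reactants: 14 (3R,4R)-4-[4-(benzyloxy)-3-methoxybenzyl]oxolane-3-carbaldehyde; 2 1-(benzyloxy)-4-bromo-2-methoxybenzene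
Product: 16 (R)-[4-(benzyloxy)-3-methoxyphenyl]{(3R,4R)-4-[4-(benzyloxy)-3-methoxybenzyl]oxolan-3-yl}methanol, via arylmagnesium bromide 15 (not isolated)
Conditions: 2, Mg turnings, THF, rt; then 14, THF, −78 °C; aq. NH4Cl
Reagents that add atoms: none
Why: Grignard 1,2-addition to the aldehyde forms the C7–aryl B bond; C7 is set by 1,2-induction from C8, since the Felkin–Anh conformer (branched C8' anti to the nucleophile, C9 beside the carbonyl oxygen) and the magnesium chelate between the carbonyl oxygen and the ring oxygen both expose the Si face, which should give 7R.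

Step 9
Reactants: 16 (R)-[4-(benzyloxy)-3-methoxyphenyl]{(3R,4R)-4-[4-(benzyloxy)-3-methoxybenzyl]oxolan-3-yl}methanol
Product: 17 4-[(R)-hydroxy{(3R,4R)-4-(4-hydroxy-3-methoxybenzyl)oxolan-3-yl}methyl]-2-methoxyphenol
Conditions: H2 (1 atm), 10% Pd/C, EtOAc, rt, stopped once the benzyl ethers are consumed
Reagents that add atoms: none
Why: Catalytic hydrogenolysis cleaves both benzyl aryl ethers; under neutral conditions at atmospheric pressure the benzylic C7–OH bond should be cleaved much more slowly, and no stereocentre is affected.

**Compound list**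

1 | 4-bromo-2-methoxyphenol | COc1cc(Br)ccc1O | starting material
2 | 1-(benzyloxy)-4-bromo-2-methoxybenzene | COc1cc(Br)ccc1OCc1ccccc1 | intermediate
3 | nitromethane | C[N+](=O)[O-] | starting material
4 | 1-(benzyloxy)-2-methoxy-4-(nitromethyl)benzene | COc1cc(C[N+](=O)[O-])ccc1OCc1ccccc1 | intermediate
5 | (tert-butyldimethylsilyloxy)acetaldehyde | CC(C)(C)[Si](C)(C)OCC=O | starting material
6 | 1-[4-(benzyloxy)-3-methoxyphenyl]-3-[(tert-butyldimethylsilyl)oxy]-1-nitropropan-2-ol, diastereomer mixture | COc1cc(C([N+](=O)[O-])C(O)CO[Si](C)(C)C(C)(C)C)ccc1OCc1ccccc1 | intermediate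
7 | methanesulfonate of 6 at the secondary hydroxyl (not isolated) | COc1cc(C([N+](=O)[O-])C(OS(C)(=O)=O)CO[Si](C)(C)C(C)(C)C)ccc1OCc1ccccc1 | intermediate
8 | tert-butyl{[(E)-3-(4-benzyloxy-3-methoxyphenyl)-3-nitroprop-2-en-1-yl]oxy}dimethylsilane | CC(C)(C)[Si](C)(C)OC/C=C(/[N+](=O)[O-])c1ccc(OCc2ccccc2)c(OC)c1 | intermediate
9 | (E)-3-[4-(benzyloxy)-3-methoxyphenyl]-3-nitroprop-2-en-1-ol | OC/C=C(/[N+](=O)[O-])c1ccc(OCc2ccccc2)c(OC)c1 | intermediate
10 | acrolein | C=CC=O | starting material
11 | N-(prop-2-en-1-ylidene)iminium benzoate of acrolein and the R catalyst (not isolated) | C=CC=[N+]1CCC[C@@H]1C(c1ccccc1)(c1ccccc1)O[Si](C)(C)C.[O-]C(=O)c1ccccc1 | intermediate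
12 | E-enamine of the R catalyst with 3-{[(E)-3-(4-benzyloxy-3-methoxyphenyl)-3-nitroprop-2-en-1-yl]oxy}propanal (not isolated) | C1C[C@@H](N(C1)/C=C/COC/C=C(/[N+](=O)[O-])c1ccc(OCc2ccccc2)c(OC)c1)C(c1ccccc1)(c1ccccc1)O[Si](C)(C)C | intermediate
13 | (3R,4S)-4-{[4-(benzyloxy)-3-methoxyphenyl](nitro)methyl}oxolane-3-carbaldehyde, ring substituents trans, both epimers at the nitro-bearing carbon | COc1cc(C([N+](=O)[O-])[C@H]2COC[C@@H]2C=O)ccc1OCc1ccccc1 | intermediate
14 | (3R,4R)-4-[4-(benzyloxy)-3-methoxybenzyl]oxolane-3-carbaldehyde | COc1cc(C[C@H]2COC[C@@H]2C=O)ccc1OCc1ccccc1 | intermediate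
15 | [4-(benzyloxy)-3-methoxyphenyl]magnesium bromide (not isolated) | COc1cc([Mg]Br)ccc1OCc1ccccc1 | intermediate
16 | (R)-[4-(benzyloxy)-3-methoxyphenyl]{(3R,4R)-4-[4-(benzyloxy)-3-methoxybenzyl]oxolan-3-yl}methanol | COc1cc(C[C@H]2COC[C@@H]2[C@@H](O)c2ccc(OCc3ccccc3)c(OC)c2)ccc1OCc1ccccc1 | intermediate
17 | 4-[(R)-hydroxy{(3R,4R)-4-(4-hydroxy-3-methoxybenzyl)oxolan-3-yl}methyl]-2-methoxyphenol | COc1cc(C[C@H]2COC[C@@H]2[C@@H](O)c2ccc(O)c(OC)c2)ccc1O | target

**Step count**

Total step count: 9. Longest linear sequence: 9 steps (1 to 17); bromide 2 re-enters in step 8.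

**Steps most likely to fail**

Step 6 (key annulation). The reversible addition of an aliphatic hydroxyl to the acrolein iminium ion may feed the enamine too slowly. Acrolein could then oligomerise, the nitroallylic alcohol could isomerise to the β-nitro aldehyde by a 1,3-proton shift, or the product nitronate could add to a second acrolein. A second concern is the sense of induction: closure through a cis topology followed by epimerisation at C8 would give the mirror-image trans aldehyde. The absolute configuration is therefore to be checked at 13 or 14, and the S catalyst used if needed.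

The fallback sets out from 4 and comes back to the route at 13. It preforms the ether so that only the C–C closure is left to the catalyst.
- Commercial 3,3-diethoxypropan-1-ol is O-allylated (NaH, allyl bromide, THF) to 3-(allyloxy)-1,1-diethoxypropane F1.
- The alkene is cleaved (O3, CH2Cl2, −78 °C, then PPh3) to 2-(3,3-diethoxypropoxy)acetaldehyde F2.
- Henry addition of 4 (Et3N cat., THF) gives nitro alcohol F3.
- MsCl/Et3N takes this through mesylate F4 to nitroalkene acetal F5.
- Amberlyst-15 in wet acetone unmasks 3-{[(E)-3-(4-benzyloxy-3-methoxyphenyl)-3-nitroprop-2-en-1-yl]oxy}propanal F6, the hydrolysed form of enamine 12.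
- With the same amine and PhCO2H, F6 should undergo the known intramolecular enamine Michael addition of an aldehyde to a nitroalkene (5-exo-trig) and give 13, with no free acrolein present.

Step 8 (Grignard addition). Facial selectivity at the aldehyde may be poor, because the two α-substituents on C8 are both ring carbons and differ only moderately in size.

The fallback sets out from 14 and comes back at 16. It replaces substrate control by catalyst control.
- Addition of 15 without useful selectivity gives 16 together with its C7 epimer F9.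
- Dess–Martin periodinane (CH2Cl2, rt) oxidises the mixture to the aryl ketone F10.
- Hydrogenation of the aryl ketone with RuH(BH4)[(S)-xylbinap][(S,S)-dpen] (H2, i-PrOH, base-free) should return the R carbinol 16, the aryl group directing the catalyst. Substrate-controlled hydride reduction is not used because it would favour the 7S epimer.

Step 7 (denitration). Fragmentation of the secondary benzylic nitro group needs heat and excess stannane. Under these conditions the free aldehyde may be reduced by hydrostannation or may undergo aldol-type loss.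

The fallback sets out from 13 and comes back at 14.
- The aldehyde is masked as the dimethyl acetal of 13 F7 (HC(OMe)3, PPTS, MeOH).
- The nitro group is removed with Bu3SnH/AIBN in toluene at 90 °C to give the dimethyl acetal of 14 F8.
- Aqueous acid (1 M HCl, THF, rt) returns aldehyde 14.

**Further compounds**

F1 | step 6 | 3-(allyloxy)-1,1-diethoxypropane | C=CCOCCC(OCC)OCC
F2 | step 6 | 2-(3,3-diethoxypropoxy)acetaldehyde | O=CCOCCC(OCC)OCC
F3 | step 6 | 1-[4-(benzyloxy)-3-methoxyphenyl]-3-(3,3-diethoxypropoxy)-1-nitropropan-2-ol, diastereomer mixture | CCOC(CCOCC(O)C([N+](=O)[O-])c1ccc(OCc2ccccc2)c(OC)c1)OCC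
F4 | step 6 | methanesulfonate of F3 at the secondary hydroxyl | CCOC(CCOCC(OS(C)(=O)=O)C([N+](=O)[O-])c1ccc(OCc2ccccc2)c(OC)c1)OCC
F5 | step 6 | (E)-1-(benzyloxy)-4-[3-(3,3-diethoxypropoxy)-1-nitroprop-1-en-1-yl]-2-methoxybenzene | CCOC(CCOC/C=C(/[N+](=O)[O-])c1ccc(OCc2ccccc2)c(OC)c1)OCC
F6 | step 6 | 3-{[(E)-3-(4-benzyloxy-3-methoxyphenyl)-3-nitroprop-2-en-1-yl]oxy}propanal | O=CCCOC/C=C(/[N+](=O)[O-])c1ccc(OCc2ccccc2)c(OC)c1
F7 | step 7 | dimethyl acetal of 13, same ring configuration, both epimers at the nitro-bearing carbon | COc1cc(C([N+](=O)[O-])[C@H]2COC[C@@H]2C(OC)OC)ccc1OCc1ccccc1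
F8 | step 7 | dimethyl acetal of 14, same ring configuration | COc1cc(C[C@H]2COC[C@@H]2C(OC)OC)ccc1OCc1ccccc1
F9 | step 8 | (S)-[4-(benzyloxy)-3-methoxyphenyl]{(3R,4R)-4-[4-(benzyloxy)-3-methoxybenzyl]oxolan-3-yl}methanol, the C7 epimer of 16 | COc1cc(C[C@H]2COC[C@@H]2[C@H](O)c2ccc(OCc3ccccc3)c(OC)c2)ccc1OCc1ccccc1
F10 | step 8 | [4-(benzyloxy)-3-methoxyphenyl]{(3R,4R)-4-[4-(benzyloxy)-3-methoxybenzyl]oxolan-3-yl}methanone | COc1cc(C[C@H]2COC[C@@H]2C(=O)c2ccc(OCc3ccccc3)c(OC)c2)ccc1OCc1ccccc1
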